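## Retrosynthetic overview

1. Target 21 ⇐ 20 by removal of the two B‑ring MOM ethers; 20 ⇐ diol 19 by Mitsunobu closure of the O1–C2 bond. The pyran ring is the only ring made; both benzene rings are bought.
2. Key disconnection: the C3–C4 bond together with the C3 stereocentre. Diol 19 (via lactol 18) ⇐ A‑ring quinone methide 17 (C4 as exocyclic CH2 on C4a, C8a as C=O) + B‑ring arylacetaldehyde 16, joined by an aminocatalytic enantioselective Michael addition/lactolisation. This is a formal [4+2] that lays C4–C3–C2–O1 onto the C4a–C8a edge and joins the two halves.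
3. Feature used: the A ring (C4a, C5‑OMe, C6‑H, C7‑OH, C8‑CHO, C8a‑O1) is a desymmetrised 2,6‑dihydroxy‑4‑methoxybenzaldehyde. C4 lies ortho to O1 and para to the C7 hydroxyl, so it is a latent quinone methide carbon. Functionalising one of the two equivalent CH positions of symmetric 3 fixes C8‑CHO against C6‑H with no A‑ring protecting group and no late formylation.
4. 17 ⇐ sulfone 6 ⇐ 3 ⇐ phloroglucinaldehyde 1. 16 ⇐ resorcinol 7 by two directed ortho‑metalations (C3' prenyl first, then the two‑carbon arm at C1').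
5. Ring order: the pyran ring forms transiently as lactol 18 in step 7 and for good in step 8.

Key step: step 7

Assumption: the sense of induction in step 7 follows the usual steric‑shielding model for diarylprolinol silyl ether enamines, which assigns the (R)‑catalyst to (3R); 3 and 9 can also be bought, which would save steps 1 and 3.

## Route

Step 1
Reactants: 1 2,4,6‑trihydroxybenzaldehyde; 2 dimethyl sulfate
Product: 3 2,6‑dihydroxy‑4‑methoxybenzaldehyde
Conditions: Me2SO4 (1.0 equiv), NaHCO3 (1.1 equiv), DMF, 40 °C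
Reagents that add atoms: dimethyl sulfate 2, COS(=O)(=O)OC
Why: Williamson O‑methylation under limiting weak base should select the 4‑OH, which is the most acidic hydroxyl (para to CHO) and the only one not tied up in a hydrogen bond to the formyl oxygen, so the symmetric ether 3 results.

Step 2
Reactants: 3 2,6‑dihydroxy‑4‑methoxybenzaldehyde; 4 formaldehyde; 5 sodium 4‑methylbenzenesulfinate
Product: 6 2,6‑dihydroxy‑4‑methoxy‑3‑[(4‑methylbenzenesulfonyl)methyl]benzaldehyde
Conditions: 37% aq. CH2O (1.05 equiv), TolSO2Na (1.5 equiv), HCO2H/H2O 1:1, rt → 40 °C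
Reagents that add atoms: formaldehyde 4, C=O; sodium 4‑methylbenzenesulfinate 5, Cc1ccc(cc1)S(=O)[O-].[Na+]
Why: Three‑component sulfonylmethylation (Mannich‑type electrophilic substitution in which the hydroxymethyl/quinone methide cation is trapped at sulfur by sulfinate) should occur at C3, which is equivalent to C5 in symmetric 3, so only one regioisomer can form.

Step 3
Reactants: 7 resorcinol; 8 chloromethyl methyl ether
Product: 9 1,3‑bis(methoxymethoxy)benzene
Conditions: MOMCl (2.4 equiv), i‑Pr2NEt (3 equiv), CH2Cl2, 0 °C → rt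
Reagents that add atoms: chloromethyl methyl ether 8, COCCl
Why: Standard base‑mediated O‑alkylation of both phenols with MOMCl installs the acetal groups that direct both later lithiations.

Step 4
Reactants: 9 1,3‑bis(methoxymethoxy)benzene; 10 1‑bromo‑3‑methylbut‑2‑ene
Product: 12 1,3‑bis(methoxymethoxy)‑2‑(3‑methylbut‑2‑en‑1‑yl)benzene, via 2‑lithio‑1,3‑bis(methoxymethoxy)benzene 11 (not isolated)
Conditions: n‑BuLi (1.1 equiv), THF, 0 °C → rt; then CuI (10 mol %), prenyl bromide, −78 °C → rt
Reagents that add atoms: 1‑bromo‑3‑methylbut‑2‑ene 10, CC(C)=CCBr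
Why: Directed ortho‑metalation occurs at C2 between the two cooperating OMOM groups, and copper‑assisted SN2 allylation of aryllithium 11 with prenyl bromide should give the linear prenyl arene.

Step 5
Reactants: 12 1,3‑bis(methoxymethoxy)‑2‑(3‑methylbut‑2‑en‑1‑yl)benzene; 13 oxirane
Product: 15 2‑[2,4‑bis(methoxymethoxy)‑3‑(3‑methylbut‑2‑en‑1‑yl)phenyl]ethan‑1‑ol, via aryllithium 14 (not isolated)
Conditions: n‑BuLi (1.2 equiv), TMEDA, THF, −20 → 0 °C; then oxirane (3 equiv, THF solution), −78 °C → rt; H2O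
Reagents that add atoms: oxirane 13, C1CO1
Why: A second directed ortho‑metalation next to an OMOM group (the two remaining ortho positions are equivalent in symmetric 12, and ring lithiation is expected to outrun deprotonation of the benzylic CH2) followed by epoxide ring‑opening with aryllithium 14 should give the 2‑arylethanol.

Step 6
Reactants: 15 2‑[2,4‑bis(methoxymethoxy)‑3‑(3‑methylbut‑2‑en‑1‑yl)phenyl]ethan‑1‑ol
Product: 16 2‑[2,4‑bis(methoxymethoxy)‑3‑(3‑methylbut‑2‑en‑1‑yl)phenyl]acetaldehyde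
Conditions: Dess–Martin periodinane (1.2 equiv), CH2Cl2, 0 °C → rt; used crude at once
Reagents that add atoms: none
Why: Dess–Martin oxidation converts the primary alcohol into the arylacetaldehyde under near‑neutral conditions that should leave the MOM acetals and the prenyl alkene untouched.

Step 7
Reactants: 6 2,6‑dihydroxy‑4‑methoxy‑3‑[(4‑methylbenzenesulfonyl)methyl]benzaldehyde; 16 2‑[2,4‑bis(methoxymethoxy)‑3‑(3‑methylbut‑2‑en‑1‑yl)phenyl]acetaldehyde (1.3 equiv)
Product: 19 3‑[(2R)‑2‑[2,4‑bis(methoxymethoxy)‑3‑(3‑methylbut‑2‑en‑1‑yl)phenyl]‑3‑hydroxypropyl]‑2,6‑dihydroxy‑4‑methoxybenzaldehyde, via quinone methide 17 (not isolated), via chroman‑2‑ol lactol 18 (not isolated)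
Conditions: (R)‑2‑[diphenyl(trimethylsilyloxy)methyl]pyrrolidine (20 mol %), NaHCO3 (2 equiv), wet CH2Cl2, 0 °C; then EtOH, NaBH4 (1 equiv), −40 °C; aq. NH4Cl
Reagents that add atoms: none
Why: Bicarbonate ionises a phenol of 6 and expels p‑toluenesulfinate to give quinone methide 17 (its para‑quinoid tautomer through the other hydroxyl is electrophilic at the same exocyclic CH2), while the amine converts 16 into its E‑enamine; Michael addition of the enamine α‑carbon to that CH2 forms C3–C4, and hydrolysis of the iminium with capture by the neighbouring phenol gives lactol 18, a formal [4+2] annulation. The closest known reaction type is the diarylprolinol silyl ether‑catalysed asymmetric addition of aldehydes to ortho‑quinone methides released in situ from 2‑(sulfonylmethyl)phenols, which also ends in chroman‑2‑ols. The pyran ring of 18 closes by 6‑exo‑trig attack of the C8a oxygen on the C2 iminium/aldehyde carbon; borohydride then reduces the open hydroxy‑aldehyde form in the same flask, so the ring is closed for good only in step 8. C3 is set by the catalyst: the CPh2OTMS group shields one face of the s‑trans E‑enamine and the quinone methide adds to the open face, which for the (R)‑catalyst should lead to (R) at C3. The step needs configurational stability of the α‑aryl aldehyde and a chemoselective reduction: the hindered catalyst re‑forms enamines from α‑branched aldehydes only slowly, the adduct rests largely as lactol and is reduced at once at −40 °C, and the aromatic aldehyde, flanked by two oxygens and present as a hydrogen‑bonded phenoxide (a vinylogous carboxylate), should be left alone by NaBH4 at that temperature. A‑ring regiochemistry needs no control, because only the hydroxyl ortho to the new CH2 can form the lactol and, later, the ether.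

Step 8
Reactants: 19 3‑[(2R)‑2‑[2,4‑bis(methoxymethoxy)‑3‑(3‑methylbut‑2‑en‑1‑yl)phenyl]‑3‑hydroxypropyl]‑2,6‑dihydroxy‑4‑methoxybenzaldehyde
Product: 20 (3R)‑3‑[2,4‑bis(methoxymethoxy)‑3‑(3‑methylbut‑2‑en‑1‑yl)phenyl]‑7‑hydroxy‑5‑methoxy‑3,4‑dihydro‑2H‑1‑benzopyran‑8‑carbaldehyde
Conditions: PPh3 (1.5 equiv), DIAD (1.5 equiv), THF (0.02 M), 0 °C → rt
Reagents that add atoms: none
Why: Intramolecular Mitsunobu etherification (6‑exo‑tet SN2 at the primary carbinol carbon C2 by the acidic C8a phenol, the only hydroxyl that can reach it) should close the pyran ring without touching C3.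

Step 9
Reactants: 20 (3R)‑3‑[2,4‑bis(methoxymethoxy)‑3‑(3‑methylbut‑2‑en‑1‑yl)phenyl]‑7‑hydroxy‑5‑methoxy‑3,4‑dihydro‑2H‑1‑benzopyran‑8‑carbaldehyde
Product: 21 (3R)‑3‑[2,4‑dihydroxy‑3‑(3‑methylbut‑2‑en‑1‑yl)phenyl]‑7‑hydroxy‑5‑methoxy‑3,4‑dihydro‑2H‑1‑benzopyran‑8‑carbaldehyde
Conditions: 3 M aq. HCl/MeOH 1:5, rt → 40 °C, stopped at full conversion
Reagents that add atoms: none
Why: Acid‑catalysed acetal solvolysis (transfer of CH2OMe to methanol) should free the two B‑ring phenols, with dilute acid and mild temperature chosen so that the ortho‑prenyl phenol is not cyclised; C3 has no pathway for epimerisation under these conditions.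

## Compound list

1 | 2,4,6‑trihydroxybenzaldehyde | O=Cc1c(O)cc(O)cc1O | starting material
2 | dimethyl sulfate | COS(=O)(=O)OC | starting material
3 | 2,6‑dihydroxy‑4‑methoxybenzaldehyde | COc1cc(O)c(C=O)c(O)c1 | intermediate
4 | formaldehyde (37% aq.) | C=O | starting material
5 | sodium 4‑methylbenzenesulfinate | Cc1ccc(cc1)S(=O)[O-].[Na+] | starting material
6 | 2,6‑dihydroxy‑4‑methoxy‑3‑[(4‑methylbenzenesulfonyl)methyl]benzaldehyde | COc1cc(O)c(C=O)c(O)c1CS(=O)(=O)c1ccc(C)cc1 | intermediate
7 | resorcinol | Oc1cccc(O)c1 | starting material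
8 | chloromethyl methyl ether | COCCl | starting material
9 | 1,3‑bis(methoxymethoxy)benzene | COCOc1cccc(OCOC)c1 | intermediate
10 | 1‑bromo‑3‑methylbut‑2‑ene (prenyl bromide) | CC(C)=CCBr | starting material
11 | 2‑lithio‑1,3‑bis(methoxymethoxy)benzene | [Li]c1c(OCOC)cccc1OCOC | intermediate
12 | 1,3‑bis(methoxymethoxy)‑2‑(3‑methylbut‑2‑en‑1‑yl)benzene | COCOc1cccc(OCOC)c1CC=C(C)C | intermediate
13 | oxirane | C1CO1 | starting material
14 | [2,4‑bis(methoxymethoxy)‑3‑(3‑methylbut‑2‑en‑1‑yl)phenyl]lithium | [Li]c1ccc(OCOC)c(CC=C(C)C)c1OCOC | intermediate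
15 | 2‑[2,4‑bis(methoxymethoxy)‑3‑(3‑methylbut‑2‑en‑1‑yl)phenyl]ethan‑1‑ol | COCOc1ccc(CCO)c(OCOC)c1CC=C(C)C | intermediate
16 | 2‑[2,4‑bis(methoxymethoxy)‑3‑(3‑methylbut‑2‑en‑1‑yl)phenyl]acetaldehyde | COCOc1ccc(CC=O)c(OCOC)c1CC=C(C)C | intermediate
17 | 2‑hydroxy‑4‑methoxy‑5‑methylidene‑6‑oxocyclohexa‑1,3‑diene‑1‑carbaldehyde (ortho‑quinone methide) | C=C1C(=O)C(C=O)=C(O)C=C1OC | intermediate
18 | (3R)‑3‑[2,4‑bis(methoxymethoxy)‑3‑(3‑methylbut‑2‑en‑1‑yl)phenyl]‑2,7‑dihydroxy‑5‑methoxy‑3,4‑dihydro‑2H‑1‑benzopyran‑8‑carbaldehyde (both C2 epimers) | COc1cc(O)c(C=O)c2c1C[C@H](c1ccc(OCOC)c(CC=C(C)C)c1OCOC)C(O)O2 | intermediate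
19 | 3‑[(2R)‑2‑[2,4‑bis(methoxymethoxy)‑3‑(3‑methylbut‑2‑en‑1‑yl)phenyl]‑3‑hydroxypropyl]‑2,6‑dihydroxy‑4‑methoxybenzaldehyde | COc1cc(O)c(C=O)c(O)c1C[C@H](c1ccc(OCOC)c(CC=C(C)C)c1OCOC)CO | intermediate
20 | (3R)‑3‑[2,4‑bis(methoxymethoxy)‑3‑(3‑methylbut‑2‑en‑1‑yl)phenyl]‑7‑hydroxy‑5‑methoxy‑3,4‑dihydro‑2H‑1‑benzopyran‑8‑carbaldehyde | COc1cc(O)c(C=O)c2c1C[C@H](c1ccc(OCOC)c(CC=C(C)C)c1OCOC)CO2 | intermediate
21 | (3R)‑3‑[2,4‑dihydroxy‑3‑(3‑methylbut‑2‑en‑1‑yl)phenyl]‑7‑hydroxy‑5‑methoxy‑3,4‑dihydro‑2H‑1‑benzopyran‑8‑carbaldehyde | COc1cc(O)c(C=O)c2c1C[C@H](c1ccc(O)c(CC=C(C)C)c1O)CO2 | target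

## Step count and risks

Total step count: 9. Longest linear sequence: 7 (steps 3, 4, 5, 6, 7, 8, 9, from resorcinol). The A‑ring branch is steps 1 and 2.

Steps most likely to fail:

Step 7. What may go wrong: loss of enantiomeric purity by enolisation of the α‑aryl aldehyde/lactol before reduction is complete, or over‑reduction of the aromatic aldehyde by borohydride. Fallback: make the enolisation productive and set C3 in the reduction instead of in the C–C bond formation. From 6 and 16, the same union run with achiral pyrrolidine (20 mol %) and NaHCO3 should give the racemic chroman‑2‑ol F1. F1 would then be reduced under dynamic kinetic resolution with a ketoreductase chosen from a commercial panel for the (R)‑alcohol (NADPH recycled with glucose/glucose dehydrogenase, phosphate buffer pH 7.5–8, DMSO co‑solvent, 30 °C). Under such conditions α‑aryl aldehydes racemise faster than the slow enantiomer is reduced, as is established for 2‑arylpropanals, and the enzyme should not accept the di‑ortho‑substituted aromatic aldehyde. The route is rejoined at diol 19.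

Step 2. What may go wrong: capture of the hydroxymethyl/quinone methide intermediate by a second molecule of 3 (methylene‑bridged diarylmethanes), or reaction at both C3 and C5. Fallback: from 3, aminomethylation with preformed Eschenmoser's salt (CH2=NMe2+ I−, MeCN, rt), in which no free formaldehyde and no benzylic cation occur, should give the Mannich base 3‑[(dimethylamino)methyl]‑2,6‑dihydroxy‑4‑methoxybenzaldehyde F2. Heating F2 with sodium 4‑methylbenzenesulfinate 5 in aqueous acetic acid should exchange dimethylamine for sulfinate through the quinone methide (the known amine–sulfinate exchange of phenolic Mannich bases) and return to sulfone 6.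

Step 9. What may go wrong: acid‑catalysed addition of a freed 2'‑ or 4'‑hydroxyl to the prenyl double bond (closure to a 2,2‑dimethylchroman) competing with acetal cleavage. Fallback: carry an allyl group, which does not ionise under these conditions, through the same sequence and turn it into prenyl at the very end. From 9 (lithiated to 11 as in step 4), allyl bromide should give 1,3‑bis(methoxymethoxy)‑2‑(prop‑2‑en‑1‑yl)benzene F3. Lithiation to the aryllithium F4 and oxirane opening should give the arylethanol F5, and Dess–Martin oxidation the arylacetaldehyde F6. The key step with 6 should give, via the lactol F7, the diol F8, and Mitsunobu closure the chroman F9. HCl/MeOH should then give the allyl triol F10. Cross‑metathesis of F10 with 2‑methylbut‑2‑ene (Grubbs second‑generation catalyst, CH2Cl2, 40 °C), which tolerates free phenols and the aldehyde, should install the prenyl group and arrive at 21.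

Further compounds
F1 | step 7 | racemic 3‑[2,4‑bis(methoxymethoxy)‑3‑(3‑methylbut‑2‑en‑1‑yl)phenyl]‑2,7‑dihydroxy‑5‑methoxy‑3,4‑dihydro‑2H‑1‑benzopyran‑8‑carbaldehyde | COc1cc(O)c(C=O)c2c1CC(c1ccc(OCOC)c(CC=C(C)C)c1OCOC)C(O)O2
F2 | step 2 | 3‑[(dimethylamino)methyl]‑2,6‑dihydroxy‑4‑methoxybenzaldehyde | CN(C)Cc1c(OC)cc(O)c(C=O)c1O
F3 | step 9 | 1,3‑bis(methoxymethoxy)‑2‑(prop‑2‑en‑1‑yl)benzene | COCOc1cccc(OCOC)c1CC=C
F4 | step 9 | [2,4‑bis(methoxymethoxy)‑3‑(prop‑2‑en‑1‑yl)phenyl]lithium | [Li]c1ccc(OCOC)c(CC=C)c1OCOC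
F5 | step 9 | 2‑[2,4‑bis(methoxymethoxy)‑3‑(prop‑2‑en‑1‑yl)phenyl]ethan‑1‑ol | COCOc1ccc(CCO)c(OCOC)c1CC=C
F6 | step 9 | 2‑[2,4‑bis(methoxymethoxy)‑3‑(prop‑2‑en‑1‑yl)phenyl]acetaldehyde | COCOc1ccc(CC=O)c(OCOC)c1CC=C
F7 | step 9 | (3R)‑3‑[2,4‑bis(methoxymethoxy)‑3‑(prop‑2‑en‑1‑yl)phenyl]‑2,7‑dihydroxy‑5‑methoxy‑3,4‑dihydro‑2H‑1‑benzopyran‑8‑carbaldehyde | COc1cc(O)c(C=O)c2c1C[C@H](c1ccc(OCOC)c(CC=C)c1OCOC)C(O)O2
F8 | step 9 | 3‑[(2R)‑2‑[2,4‑bis(methoxymethoxy)‑3‑(prop‑2‑en‑1‑yl)phenyl]‑3‑hydroxypropyl]‑2,6‑dihydroxy‑4‑methoxybenzaldehyde | COc1cc(O)c(C=O)c(O)c1C[C@H](c1ccc(OCOC)c(CC=C)c1OCOC)CO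
F9 | step 9 | (3R)‑3‑[2,4‑bis(methoxymethoxy)‑3‑(prop‑2‑en‑1‑yl)phenyl]‑7‑hydroxy‑5‑methoxy‑3,4‑dihydro‑2H‑1‑benzopyran‑8‑carbaldehyde | COc1cc(O)c(C=O)c2c1C[C@H](c1ccc(OCOC)c(CC=C)c1OCOC)CO2
F10 | step 9 | (3R)‑3‑[2,4‑dihydroxy‑3‑(prop‑2‑en‑1‑yl)phenyl]‑7‑hydroxy‑5‑methoxy‑3,4‑dihydro‑2H‑1‑benzopyran‑8‑carbaldehyde | COc1cc(O)c(C=O)c2c1C[C@H](c1ccc(O)c(CC=C)c1O)CO2
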